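**Plan**

- Retrosynthesis: the central O-benzyl group and the two C3 carboxyl groups of the outer units are removed first. Each outer phenolic ring is then cut at C1–C2 and C3–C4, which releases C2–C3 as an acrylate and leaves a 3-aryl-7-methoxyphthalide.
- Enabling feature: in each 4-hydroxy-5-methoxynaphthalen-1-yl unit, the biaryl carbon C1 and the carbinol carbon C4 are bonded to C8a and C4a of the methoxy-bearing benzo ring. C3 and C1 of a phthalide are bonded to C3a and C7a in the same way, and the 5-OMe corresponds to the phthalide 7-OMe.
- The two phthalide C3–aryl bonds (the later biaryl bonds) are cut to a central naphthalene-2,4-dicarbaldehyde and ortho-lithiated N,N-diethyl-2-methoxybenzamide. The dialdehyde comes from 2,4-dibromination of 8-methoxynaphthalen-1-ol.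
- Forward order: the central naphthalene is functionalised at C2 and C4, both lactone rings are closed, both outer phenolic rings are closed in one operation, and the esters and the benzyl group are then removed.
- Stereochemistry: the target has no stereocentre. The two phthalide stereocentres are transient and are erased on aromatisation.

Key step: step 6

Remark: the structure specifies no axial configuration, so the two biaryl axes are treated as freely rotating and nothing stereochemical has to be set.

**Route**

Step 1
Reactants: 1 naphthalene-1,8-diol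
Product: 2 8-methoxynaphthalen-1-ol
Conditions: MeI (1.05 equiv), K2CO3 (1.1 equiv), acetone, reflux
Reagents that add atoms: iodomethane, CI
Why: Williamson etherification should stop at the monoether, because the hydroxyl left in 2 is hydrogen-bonded to the peri methoxy oxygen and is much less acidic than the first one.

Step 2
Reactants: 2 8-methoxynaphthalen-1-ol
Product: 3 2,4-dibromo-8-methoxynaphthalen-1-ol
Conditions: NBS (2.05 equiv), i-Pr2NH (cat.), CH2Cl2, 0 °C to rt, dark
Reagents that add atoms: N-bromosuccinimide, O=C1CCC(=O)N1Br
Why: Electrophilic aromatic bromination should take place twice on the free naphthol ring, ortho (C2) and para (C4) to the hydroxyl as in the 2,4-dibromination of 1-naphthol, because amine-mediated bromine transfer runs through the phenol and leaves the methyl ether ring alone.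

Step 3
Reactants: 3 2,4-dibromo-8-methoxynaphthalen-1-ol
Product: 4 1-(benzyloxy)-2,4-dibromo-8-methoxynaphthalene
Conditions: BnBr (1.3 equiv), K2CO3 (2 equiv), DMF, 60 °C
Reagents that add atoms: benzyl bromide, BrCc1ccccc1
Why: Williamson benzylation of the acidified dibromonaphthol installs an ether that should tolerate organolithiums, lithium amide base, TsOH and trifluoroacetic acid and that is removed at the end by hydrogenolysis.

Step 4
Reactants: 4 1-(benzyloxy)-2,4-dibromo-8-methoxynaphthalene
Product: 6 1-(benzyloxy)-8-methoxynaphthalene-2,4-dicarbaldehyde, via 2,4-dilithio-1-(benzyloxy)-8-methoxynaphthalene 5 (not isolated)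
Conditions: t-BuLi (4.4 equiv), THF, −78 °C; DMF (6 equiv), −78 to 0 °C; H2O
Reagents that add atoms: N,N-dimethylformamide, CN(C)C=O
Why: Double bromine–lithium exchange (two equivalents of t-BuLi per bromine, as used for alkoxy-substituted meta-dibromoarenes) followed by Bouveault-type formylation should give the dialdehyde, since the tetrahedral DMF adducts persist until aqueous hydrolysis.

Step 5
Reactants: 6 1-(benzyloxy)-8-methoxynaphthalene-2,4-dicarbaldehyde; 7 N,N-diethyl-2-methoxybenzamide (2.6 equiv)
Product: 10 3,3'-[1-(benzyloxy)-8-methoxynaphthalene-2,4-diyl]bis(7-methoxy-2-benzofuran-1(3H)-one) (diastereomer mixture), via ortho-lithiated benzamide 8 (not isolated), via bis(hydroxy amide) 9 (not isolated)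
Conditions: 7, s-BuLi, TMEDA, THF, −78 °C; 6, −78 °C to rt; H2O; then TsOH·H2O (2.5 equiv), PhMe, 80 °C
Reagents that add atoms: none
Why: Amide-directed ortho-metalation lithiates 7 at C6, next to the carboxamide and remote from the methoxy group; 1,2-addition to both aldehydes and acid-mediated lactonisation with loss of diethylamine should then give two 3-aryl-7-methoxyphthalides, whose two uncontrolled stereocentres are erased in step 6.

Step 6
Reactants: 10 3,3'-[1-(benzyloxy)-8-methoxynaphthalene-2,4-diyl]bis(7-methoxy-2-benzofuran-1(3H)-one); 11 tert-butyl acrylate (3 equiv, two incorporated)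
Product: 14 di-tert-butyl 4,4'-[1-(benzyloxy)-8-methoxynaphthalene-2,4-diyl]bis(1-hydroxy-8-methoxynaphthalene-2-carboxylate), via dilithiated bis(phthalide) 12 (not isolated), via bis(hydroxytetralone keto ester) 13 (not isolated)
Conditions: LiN(i-Pr)2 (2.4 equiv), THF, −78 °C; 11 added slowly, −78 to 0 °C; AcOH; then TsOH·H2O (cat.), CH2Cl2, rt
Reagents that add atoms: none
Why: LiN(i-Pr)2 removes the C3 hydrogen of each lactone, which is benzylic, attached to the ring oxygen and conjugated with the lactone carbonyl through the benzo ring, so the bis(isobenzofuranolate) 12 should form while the much less acidic OCH2Ph and OCH3 groups stay untouched. Each carbanion adds to the CH2 terminus of 11 (forming C1–C2 of an outer unit) and the ester enolate so formed acylates itself on the neighbouring lactone carbonyl (forming C3–C4) in a Dieckmann-type closure that is 6-exo-trig for both new rings; collapse of the bridged hemiketal alkoxide and proton transfer give the stabilised β-keto ester enolate of 13, which makes the sequence irreversible. The closest known reaction type is the phthalide-anion Michael–Dieckmann naphthol annulation (a Hauser-type annulation run without a leaving group at C3 and completed by dehydration). Catalytic TsOH then ionises each doubly benzylic tertiary alcohol, and loss of water followed by enolisation should aromatise both rings without cleaving the tert-butyl esters. No stereocentre remains, because the two carbinol centres and the two ester-bearing centres of 13 all become sp2, so every diastereomer of 10 and 13 converges on 14. The selectivity needed is regiochemical (hydroxyl peri to methoxyl, ester next to the hydroxyl) and is fixed by the substrate, because the lactone carbonyl already sits beside the 7-methoxy carbon and the acrylate can bridge C3 and C1 in one sense only; slow addition of 11 at −78 °C and the fast intramolecular acylation should keep acrylate oligomerisation in check.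

Step 7
Reactants: 14 di-tert-butyl 4,4'-[1-(benzyloxy)-8-methoxynaphthalene-2,4-diyl]bis(1-hydroxy-8-methoxynaphthalene-2-carboxylate)
Product: 16 4,4'-[1-(benzyloxy)-8-methoxynaphthalene-2,4-diyl]bis(8-methoxynaphthalen-1-ol), via dicarboxylic acid 15 (not isolated)
Conditions: TFA/CH2Cl2 (1:4), 0 °C to rt; evaporate; then Cu powder (cat.), quinoline, 190 °C, Ar
Reagents that add atoms: none
Why: Acidolysis of the tert-butyl esters (loss of isobutene) followed by thermal protodecarboxylation of the 1-hydroxy-2-naphthoic acids, which react through their keto tautomers as β-keto acids, should remove both carboxyl carbons while the benzyl and methyl ethers stay intact.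

Step 8
Reactants: 16 4,4'-[1-(benzyloxy)-8-methoxynaphthalene-2,4-diyl]bis(8-methoxynaphthalen-1-ol)
Product: 17 2,4-bis(4-hydroxy-5-methoxynaphthalen-1-yl)-8-methoxynaphthalen-1-ol (target)
Conditions: H2 (1 atm), Pd/C (10%), EtOAc/MeOH, rt, product handled under Ar
Reagents that add atoms: none
Why: Catalytic hydrogenolysis of the aryl benzyl ether should free the central hydroxyl without touching the naphthalene rings or the methyl ethers at atmospheric pressure.

**Compound list**

1 | naphthalene-1,8-diol | Oc1cccc2cccc(O)c12 | starting material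
2 | 8-methoxynaphthalen-1-ol | COc1cccc2cccc(O)c12 | intermediate
3 | 2,4-dibromo-8-methoxynaphthalen-1-ol | COc1cccc2c(Br)cc(Br)c(O)c12 | intermediate
4 | 1-(benzyloxy)-2,4-dibromo-8-methoxynaphthalene | COc1cccc2c(Br)cc(Br)c(OCc3ccccc3)c12 | intermediate
5 | 1-(benzyloxy)-2,4-dilithio-8-methoxynaphthalene | COc1cccc2c([Li])cc([Li])c(OCc3ccccc3)c12 | intermediate
6 | 1-(benzyloxy)-8-methoxynaphthalene-2,4-dicarbaldehyde | COc1cccc2c(C=O)cc(C=O)c(OCc3ccccc3)c12 | intermediate
7 | N,N-diethyl-2-methoxybenzamide | CCN(CC)C(=O)c1ccccc1OC | starting material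
8 | N,N-diethyl-2-lithio-6-methoxybenzamide | CCN(CC)C(=O)c1c([Li])cccc1OC | intermediate
9 | 2,2'-{[1-(benzyloxy)-8-methoxynaphthalene-2,4-diyl]bis(hydroxymethylene)}bis(N,N-diethyl-6-methoxybenzamide), diastereomer mixture | COc1cccc2c(C(O)c3cccc(OC)c3C(=O)N(CC)CC)cc(C(O)c3cccc(OC)c3C(=O)N(CC)CC)c(OCc3ccccc3)c12 | intermediate
10 | 3,3'-[1-(benzyloxy)-8-methoxynaphthalene-2,4-diyl]bis(7-methoxy-2-benzofuran-1(3H)-one), diastereomer mixture | COc1cccc2c(C3OC(=O)c4c(OC)cccc34)cc(C3OC(=O)c4c(OC)cccc34)c(OCc3ccccc3)c12 | intermediate
11 | tert-butyl acrylate | C=CC(=O)OC(C)(C)C | starting material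
12 | 3,3'-dilithio derivative of 10 (bis(isobenzofuranolate), drawn as the C-lithio form) | COc1cccc2c(C3([Li])OC(=O)c4c(OC)cccc34)cc(C3([Li])OC(=O)c4c(OC)cccc34)c(OCc3ccccc3)c12 | intermediate
13 | di-tert-butyl 4,4'-[1-(benzyloxy)-8-methoxynaphthalene-2,4-diyl]bis(4-hydroxy-8-methoxy-1-oxo-1,2,3,4-tetrahydronaphthalene-2-carboxylate), diastereomer mixture | COc1cccc2c(C3(O)CC(C(=O)OC(C)(C)C)C(=O)c4c(OC)cccc34)cc(C3(O)CC(C(=O)OC(C)(C)C)C(=O)c4c(OC)cccc34)c(OCc3ccccc3)c12 | intermediate
14 | di-tert-butyl 4,4'-[1-(benzyloxy)-8-methoxynaphthalene-2,4-diyl]bis(1-hydroxy-8-methoxynaphthalene-2-carboxylate) | COc1cccc2c(-c3cc(C(=O)OC(C)(C)C)c(O)c4c(OC)cccc34)cc(-c3cc(C(=O)OC(C)(C)C)c(O)c4c(OC)cccc34)c(OCc3ccccc3)c12 | intermediate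
15 | 4,4'-[1-(benzyloxy)-8-methoxynaphthalene-2,4-diyl]bis(1-hydroxy-8-methoxynaphthalene-2-carboxylic acid) | COc1cccc2c(-c3cc(C(=O)O)c(O)c4c(OC)cccc34)cc(-c3cc(C(=O)O)c(O)c4c(OC)cccc34)c(OCc3ccccc3)c12 | intermediate
16 | 4,4'-[1-(benzyloxy)-8-methoxynaphthalene-2,4-diyl]bis(8-methoxynaphthalen-1-ol) | COc1cccc2c(-c3ccc(O)c4c(OC)cccc34)cc(-c3ccc(O)c4c(OC)cccc34)c(OCc3ccccc3)c12 | intermediate
17 | 2,4-bis(4-hydroxy-5-methoxynaphthalen-1-yl)-8-methoxynaphthalen-1-ol | COc1cccc2c(-c3cc(-c4ccc(O)c5c(OC)cccc45)c4cccc(OC)c4c3O)ccc(O)c12 | target

**Step count**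

Total steps: 8. Longest linear sequence: 8 (steps 1 to 8 from naphthalene-1,8-diol; 7 and 11 enter as purchased materials).

**Steps most likely to fail**

Step 6. The second annulation may stall because conjugate addition of the carbanion beside the peri position is slow. The acrylate may also be consumed by anionic oligomerisation before both arms have reacted. The fallback makes the same four bonds by cycloaddition instead of ionic addition. It sets out from 10, which is deprotonated with LiN(i-Pr)2 and silylated with Me3SiCl in THF at −78 °C to give the bis(silyl ketene acetal) 1-(benzyloxy)-8-methoxy-2,4-bis[4-methoxy-3-(trimethylsilyloxy)-2-benzofuran-1-yl]naphthalene F1, a bis(1-siloxy-3-arylisobenzofuran). F1 is heated with 11 in PhMe at 80 °C in a double Diels–Alder reaction, in which the siloxy-bearing terminus directs the ester carbon next to itself, to give the bis(oxygen-bridged cycloadduct) F2. Catalytic TsOH in CH2Cl2 then opens both bridges, removes the silyl groups and dehydrates, and the route is rejoined at 14.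

Step 4. The second halogen–lithium exchange may be incomplete, or the aryllithium beside the benzyl ether may be protonated or may trigger benzylic deprotonation, so that mono-formylated material results. The fallback introduces the formyl carbons without organolithium chemistry. It sets out from 4, which undergoes a double Suzuki–Miyaura coupling with potassium vinyltrifluoroborate (PdCl2(dppf), Cs2CO3, THF/H2O, 80 °C) to give 1-(benzyloxy)-8-methoxy-2,4-divinylnaphthalene F3. Lemieux–Johnson cleavage (K2OsO4·2H2O cat., NaIO4, 2,6-lutidine, dioxane/H2O, rt) then converts both vinyl groups into formyl groups, and the route is rejoined at 6.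

Step 7. Heating the dicarboxylic acid may cause incomplete loss of the second carboxyl group, oxidative degradation of the free naphthols, or acid-induced transfer of benzyl or tert-butyl cations to the electron-rich rings. The fallback removes the carboxyl carbon before aromatisation, while it is still part of a true β-keto ester. It sets out from 10, which is annulated as in step 6 but with allyl acrylate, and is quenched with acetic acid without the TsOH treatment, to give the diallyl bis(4-hydroxy-1-oxotetralin-2-carboxylate) F4. Pd(PPh3)4 and morpholine in THF at room temperature remove the allyl groups, and the β-keto acids lose carbon dioxide spontaneously to give the bis(4-hydroxy-1-tetralone) F5. Catalytic TsOH in CH2Cl2 then dehydrates and aromatises both rings, and the route is rejoined at 16.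

**Further compounds**

F1 | step 6 | 1-(benzyloxy)-8-methoxy-2,4-bis[4-methoxy-3-(trimethylsilyloxy)-2-benzofuran-1-yl]naphthalene | COc1cccc2c(C3=C4C=CC=C(OC)C4=C(O[Si](C)(C)C)O3)cc(C3=C4C=CC=C(OC)C4=C(O[Si](C)(C)C)O3)c(OCc3ccccc3)c12
F2 | step 6 | di-tert-butyl 4,4'-[1-(benzyloxy)-8-methoxynaphthalene-2,4-diyl]bis[8-methoxy-1-(trimethylsilyloxy)-1,2,3,4-tetrahydro-1,4-epoxynaphthalene-2-carboxylate], isomer mixture | COc1cccc2c(C34CC(C(=O)OC(C)(C)C)C(O[Si](C)(C)C)(O3)c5c(OC)cccc45)cc(C34CC(C(=O)OC(C)(C)C)C(O[Si](C)(C)C)(O3)c5c(OC)cccc45)c(OCc3ccccc3)c12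
F3 | step 4 | 1-(benzyloxy)-8-methoxy-2,4-divinylnaphthalene | COc1cccc2c(C=C)cc(C=C)c(OCc3ccccc3)c12
F4 | step 7 | diallyl 4,4'-[1-(benzyloxy)-8-methoxynaphthalene-2,4-diyl]bis(4-hydroxy-8-methoxy-1-oxo-1,2,3,4-tetrahydronaphthalene-2-carboxylate), diastereomer mixture | COc1cccc2c(C3(O)CC(C(=O)OCC=C)C(=O)c4c(OC)cccc34)cc(C3(O)CC(C(=O)OCC=C)C(=O)c4c(OC)cccc34)c(OCc3ccccc3)c12
F5 | step 7 | 4,4'-[1-(benzyloxy)-8-methoxynaphthalene-2,4-diyl]bis(4-hydroxy-8-methoxy-3,4-dihydronaphthalen-1(2H)-one), diastereomer mixture | COc1cccc2c(C3(O)CCC(=O)c4c(OC)cccc34)cc(C3(O)CCC(=O)c4c(OC)cccc34)c(OCc3ccccc3)c12
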